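**Retrosynthetic overview**

1. Target: 15-(hydrogen malonate) of ent-labdane-8,15,18-triol. Last disconnections: hydrogenolysis of a benzyl malonate and the C18 benzyl ether; C8 (OH and C17) by hydride opening of an 8,17-epoxide; C9–C11 by Negishi coupling of a C9 enol triflate with a C11–C15 zinc reagent cut from (S)-citronellol (C13).
2. Feature the strategy rests on: quaternary C4 of ring A, bonded to C5, carries the C19 methyl and the oxidised C18. These two are the methyl and the CH2 terminus of a 1,1-disubstituted alkene C4=C18 held three carbons (C1–C3) away from C10.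
3. Key disconnection: C4–C5 (and C18–B) by palladium-catalysed 6-exo carbopalladation of the ring B C5 enol triflate onto C4=C18, terminated by borylation with B2pin2; the boronate later becomes C18–OH.
4. Ring order: ring B comes from 2-methylcyclohexane-1,3-dione (C-allylation, then enzymatic desymmetrisation sets C10); ring A is closed in the key step; C5, C9 and C8 are set afterwards on the bicycle.

Key step: step 8

Remark (assumption): labdane numbering is used throughout; in step 8 (R)-BINAP is taken as the ligand enantiomer matched with the C10 centre, and the mirror-image ligand would be used without other change if a comparison run says otherwise.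
Remark (assumption): the ketoreductase of step 2 is taken to show the (2S,3S) selectivity known for baker's yeast with this dione.

**Route**

Step 1
Reactants: 1 2-methylcyclohexane-1,3-dione; 2 allyl bromide
Product: 3 2-allyl-2-methylcyclohexane-1,3-dione
Conditions: 1 M aq NaOH, Bu4NI (cat.), rt
Reagents that add atoms: none
Why: C-allylation of the 1,3-dione enolate in water, where hydrogen bonding at the enolate oxygen favours C- over O-alkylation.

Step 2
Reactants: 3 2-allyl-2-methylcyclohexane-1,3-dione
Product: 4 (2S,3S)-2-allyl-3-hydroxy-2-methylcyclohexan-1-one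
Conditions: ketoreductase, NADP+ (cat.), i-PrOH, phosphate buffer pH 7, 30 °C
Reagents that add atoms: none
Why: Enzymatic desymmetrising reduction of one of the two enantiotopic carbonyls, known for this dione, fixes the quaternary carbon (future C10) as S by the enzyme's choice of carbonyl; the carbinol (future C9) is erased in step 7.

Step 3
Reactants: 4 (2S,3S)-2-allyl-3-hydroxy-2-methylcyclohexan-1-one
Product: 5 (2S,3S)-2-allyl-3-(tert-butyldimethylsilyloxy)-2-methylcyclohexan-1-one
Conditions: TBSCl, imidazole, DMF, 40 °C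
Reagents that add atoms: tert-butyldimethylsilyl chloride, CC(C)(C)[Si](C)(C)Cl
Why: Standard silylation masks the carbinol so that the remaining ketone (future C5) alone is enolised later.

Step 4
Reactants: 5 (2S,3S)-2-allyl-3-(tert-butyldimethylsilyloxy)-2-methylcyclohexan-1-one; 6 2-bromopropene
Product: 8 (2S,3S)-3-(tert-butyldimethylsilyloxy)-2-methyl-2-(4-methylpent-4-en-1-yl)cyclohexan-1-one, via B-alkyl-9-BBN adduct 7 (not isolated)
Conditions: 9-BBN, THF, 0 °C to rt; then 6, PdCl2(dppf), 3 M aq K3PO4, DMF, 50 °C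
Reagents that add atoms: none
Why: Anti-Markovnikov hydroboration of the monosubstituted alkene should outpace reduction of the ketone shielded by the quaternary carbon, and the B-alkyl Suzuki–Miyaura coupling then installs C4, C18 and C19.

Step 5
Reactants: 8 (2S,3S)-3-(tert-butyldimethylsilyloxy)-2-methyl-2-(4-methylpent-4-en-1-yl)cyclohexan-1-one
Product: 10 (5S,6S)-5-(tert-butyldimethylsilyloxy)-6-methyl-6-(4-methylpent-4-en-1-yl)cyclohex-1-en-1-yl trifluoromethanesulfonate, via potassium enolate 9 (not isolated)
Conditions: KN(SiMe3)2, THF, −78 °C; then PhNTf2, −78 to 0 °C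
Reagents that add atoms: N-phenylbis(trifluoromethanesulfonimide), O=S(=O)(N(c1ccccc1)S(=O)(=O)C(F)(F)F)C(F)(F)F
Why: The ketone has α-hydrogens only at C6 (C10 is quaternary), so enolisation and O-sulfonylation give a single enol triflate.

Step 6
Reactants: 10 (5S,6S)-5-(tert-butyldimethylsilyloxy)-6-methyl-6-(4-methylpent-4-en-1-yl)cyclohex-1-en-1-yl trifluoromethanesulfonate
Product: 11 (5S,6S)-5-hydroxy-6-methyl-6-(4-methylpent-4-en-1-yl)cyclohex-1-en-1-yl trifluoromethanesulfonate
Conditions: HF·pyridine, pyridine, THF, 0 °C to rt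
Reagents that add atoms: none
Why: Buffered fluoride desilylation, which enol triflates and isolated alkenes tolerate.

Step 7
Reactants: 11 (5S,6S)-5-hydroxy-6-methyl-6-(4-methylpent-4-en-1-yl)cyclohex-1-en-1-yl trifluoromethanesulfonate
Product: 12 (R)-6-methyl-6-(4-methylpent-4-en-1-yl)-5-oxocyclohex-1-en-1-yl trifluoromethanesulfonate (ring B keto enol triflate)
Conditions: Dess–Martin periodinane, NaHCO3, CH2Cl2, rt
Reagents that add atoms: none
Why: Dess–Martin oxidation returns the C9 ketone; C10 is quaternary, so it can neither epimerise nor let the ketone conjugate with C5=C6.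

Step 8
Reactants: 12 ring B keto enol triflate; 13 bis(pinacolato)diboron
Product: 14 C18 pinacol boronate of the ent-decal-5-en-9-one (C19 methyl cis to C20)
Conditions: Pd(OAc)2 (5 mol %), (R)-BINAP (7.5 mol %), KOAc (2 equiv), toluene, 80 °C
Reagents that add atoms: none
Why: Zerovalent palladium (formed from Pd(OAc)2, the phosphine and B2pin2) adds oxidatively to the C5–OTf bond, the cationic alkenylpalladium inserts the C4=C18 alkene syn (C5 to C4, palladium to C18), and the neopentyl C18–palladium species, which has no β-hydrogen because C4 is quaternary, is transmetalated by B2pin2 with acetate assistance and reductively eliminated to the C18–B bond. The closest known reaction type is the domino Heck cyclisation and borylation (carboborylation) of alkene-tethered aryl or alkenyl halides and triflates with B2pin2. Ring A is closed in the 6-exo-trig mode. The only new stereocentre, C4, is fixed by the face of C5 toward which palladium leaves: H6 keeps palladium out of the plane of C5=C6, so the Pd–C5/C4=C18 four-centre array stands across that plane and C18 ends on the palladium face; with palladium on the face anti to the C20 methyl, C18 comes out trans and the C19 methyl cis to C20. That facial selectivity is the one the step needs; it is to be secured by the C20 methyl on C10, which eclipses palladium in the competing array, reinforced by the matched BINAP ligand on cationic palladium (triflate, no halide). The step also needs insertion to outrun borylation of the alkenylpalladium and boron capture to outrun 3-exo attack of C18–palladium on C5=C6, which the intramolecular 6-exo insertion and the excess of B2pin2 with KOAc should provide.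

Step 9
Reactants: 14 C18 pinacol boronate of the ent-decal-5-en-9-one
Product: 15 18-hydroxy ent-decal-5-en-9-one
Conditions: NaBO3·4H2O, THF/H2O, rt
Reagents that add atoms: sodium perborate tetrahydrate (peroxoborate salt), [Na+].[Na+].O[B-]1(O)OO[B-](O)(O)OO1
Why: Perborate oxidation of the alkyl boronate (1,2-shift of C18 from boron to oxygen) is mild enough for the ketone and the alkene.

Step 10
Reactants: 15 18-hydroxy ent-decal-5-en-9-one
Product: 16 18-hydroxy trans-decalin-9-one (H5 trans to C20)
Conditions: H2 (1 bar), [Ir(cod)(PCy3)(py)]PF6 (5 mol %), CH2Cl2, rt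
Reagents that add atoms: none
Why: Hydroxyl-directed homogeneous hydrogenation with Crabtree's catalyst: iridium held by the C18 hydroxyl adds H2 to C5=C6 from the face anti to the axial C19 and C20 methyl groups, which sets H5 trans to C20.

Step 11
Reactants: 16 18-hydroxy trans-decalin-9-one
Product: 17 18-benzyloxy trans-decalin-9-one
Conditions: benzyl 2,2,2-trichloroacetimidate, TfOH (cat.), CH2Cl2/cyclohexane, 0 °C to rt
Reagents that add atoms: benzyl 2,2,2-trichloroacetimidate, ClC(Cl)(Cl)C(=N)OCc1ccccc1
Why: Acid-catalysed imidate benzylation protects the neopentyl alcohol without base, so the enolisable C9 ketone is not touched.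

Step 12
Reactants: 17 18-benzyloxy trans-decalin-9-one
Product: 19 18-benzyloxy C9 enol triflate (C8=C9), via potassium enolate 18 (not isolated)
Conditions: KN(SiMe3)2, THF, −78 °C; then PhNTf2, −78 to 0 °C
Reagents that add atoms: N-phenylbis(trifluoromethanesulfonimide), O=S(=O)(N(c1ccccc1)S(=O)(=O)C(F)(F)F)C(F)(F)F
Why: The C9 ketone can enolise only toward C8, so O-triflation gives the single C8=C9 enol triflate.

Step 13
Reactants: 20 (S)-citronellol
Product: 21 (S)-citronellyl pivalate
Conditions: PivCl, pyridine, DMAP (cat.), CH2Cl2, 0 °C to rt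
Reagents that add atoms: pivaloyl chloride, CC(C)(C)C(=O)Cl
Why: Acylation of the primary alcohol gives an ester that survives the oxidative, organozinc and borane steps and is removed by LiAlH4 in step 21.

Step 14
Reactants: 21 (S)-citronellyl pivalate
Product: 22 (S)-4-methyl-6-(pivaloyloxy)hexanoic acid
Conditions: RuCl3·xH2O (2 mol %), NaIO4, EtOAc/MeCN/H2O, rt
Reagents that add atoms: sodium periodate, [Na+].[O-]I(=O)(=O)=O; water, O
Why: RuO4-catalysed oxidative cleavage of the trisubstituted alkene gives the acid and acetone and leaves the remote C13 stereocentre untouched.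

Step 15
Reactants: 22 (S)-4-methyl-6-(pivaloyloxy)hexanoic acid
Product: 23 (R)-5-iodo-3-methylpentyl pivalate
Conditions: PhI(OAc)2, I2, cyclohexane, hν (tungsten lamp), reflux
Reagents that add atoms: iodine, II
Why: Hunsdiecker-type iododecarboxylation through the acyl hypoiodite removes one carbon and leaves the primary iodide at the future C11.

Step 16
Reactants: 23 (R)-5-iodo-3-methylpentyl pivalate; 19 18-benzyloxy C9 enol triflate
Product: 25 18-benzyloxy-15-pivaloyloxy-17-nor-ent-labd-8-ene, via alkylzinc iodide 24 (not isolated)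
Conditions: Zn dust, LiCl, THF, 40 °C; then 19, Pd(OAc)2 (3 mol %), SPhos (6 mol %), THF, 50 °C
Reagents that add atoms: none
Why: LiCl-assisted zinc insertion into the primary iodide followed by Negishi coupling with the enol triflate forms C9–C11 and tolerates the ester.

Step 17
Reactants: 25 18-benzyloxy-15-pivaloyloxy-17-nor-ent-labd-8-ene
Product: 27 18-benzyloxy-15-pivaloyloxy-17-nor-ent-labdan-8-ol (8-OH and H9 trans to C20), via C8 alkylborane 26 (not isolated)
Conditions: BH3·THF, THF, 0 °C to rt; then NaBO3·4H2O, H2O, rt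
Reagents that add atoms: sodium perborate tetrahydrate (peroxoborate salt), [Na+].[Na+].O[B-]1(O)OO[B-](O)(O)OO1
Why: Hydroboration–oxidation: borane adds syn from the face anti to the C20 methyl, boron at the less substituted C8 and hydrogen at C9, which sets H9 trans to C20 (chain equatorial).

Step 18
Reactants: 27 18-benzyloxy-15-pivaloyloxy-17-nor-ent-labdan-8-ol
Product: 28 18-benzyloxy-15-pivaloyloxy-17-nor-ent-labdan-8-one
Conditions: Dess–Martin periodinane, NaHCO3, CH2Cl2, rt
Reagents that add atoms: none
Why: Dess–Martin oxidation gives the C8 ketone; C9 already carries its chain equatorial, the thermodynamically preferred arrangement next to the ketone.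

Step 19
Reactants: 28 18-benzyloxy-15-pivaloyloxy-17-nor-ent-labdan-8-one
Product: 29 18-benzyloxy-15-pivaloyloxy-ent-labd-8(17)-ene
Conditions: Ph3PCH3Br, KN(SiMe3)2, THF, 0 °C; then 28, rt to 60 °C
Reagents that add atoms: methyltriphenylphosphonium bromide, C[P+](c1ccccc1)(c1ccccc1)c1ccccc1.[Br-]
Why: Wittig methylenation of the hindered ketone brings in C17, a standard operation on 17-nor-8-oxolabdanes.

Step 20
Reactants: 29 18-benzyloxy-15-pivaloyloxy-ent-labd-8(17)-ene
Product: 30 8,17-epoxide of 29 (oxygen trans to C20)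
Conditions: mCPBA, NaHCO3, CH2Cl2, 0 °C
Reagents that add atoms: 3-chloroperoxybenzoic acid, OOC(=O)c1cccc(Cl)c1
Why: Prilezhaev epoxidation of the exocyclic alkene from the face anti to the axial C20 methyl (equatorial attack) places the oxygen on C8 trans to C20.

Step 21
Reactants: 30 8,17-epoxide
Product: 31 18-benzyloxy-ent-labdane-8,15-diol (8-OH trans and C17 cis to C20)
Conditions: LiAlH4, THF, 0 to 50 °C
Reagents that add atoms: none
Why: Hydride opens the spiro-epoxide by SN2 attack at the primary C17, keeping the C8–O bond and its configuration, and cleaves the pivalate in the same operation.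

Step 22
Reactants: 31 18-benzyloxy-ent-labdane-8,15-diol
Product: 32 benzyl malonate of 31 at O15
Conditions: benzyl hydrogen malonate, EDC·HCl, DMAP (cat.), CH2Cl2, 0 °C to rt
Reagents that add atoms: benzyl hydrogen malonate, OC(=O)CC(=O)OCc1ccccc1
Why: Steglich-type carbodiimide esterification acylates the primary C15 hydroxyl, while the tertiary C8 hydroxyl is too hindered to react.

Step 23
Reactants: 32 benzyl malonate of 31 at O15
Product: 33 target CNP0324566.1
Conditions: H2 (1 bar), 10% Pd/C, EtOAc/EtOH, rt
Reagents that add atoms: none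
Why: Hydrogenolysis removes the benzyl ester and the C18 benzyl ether together under neutral conditions that leave the malonate half-ester and the tertiary alcohol intact.

**Compound list**

1 | 2-methylcyclohexane-1,3-dione | CC1C(=O)CCCC1=O | starting material
2 | allyl bromide | C=CCBr | starting material
3 | 2-allyl-2-methylcyclohexane-1,3-dione | C=CCC1(C)C(=O)CCCC1=O | intermediate
4 | (2S,3S)-2-allyl-3-hydroxy-2-methylcyclohexan-1-one | O[C@H]1CCCC(=O)[C@@]1(C)CC=C | intermediate
5 | (2S,3S)-2-allyl-3-(tert-butyldimethylsilyloxy)-2-methylcyclohexan-1-one | CC(C)(C)[Si](C)(C)O[C@H]1CCCC(=O)[C@@]1(C)CC=C | intermediate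
6 | 2-bromopropene | CC(Br)=C | starting material
7 | B-alkyl-9-BBN adduct of 5 (9-BBN on the terminal carbon of the former allyl group) | CC(C)(C)[Si](C)(C)O[C@H]1CCCC(=O)[C@@]1(C)CCCB2C3CCCC2CCC3 | intermediate (not isolated)
8 | (2S,3S)-3-(tert-butyldimethylsilyloxy)-2-methyl-2-(4-methylpent-4-en-1-yl)cyclohexan-1-one | CC(C)(C)[Si](C)(C)O[C@H]1CCCC(=O)[C@@]1(C)CCCC(C)=C | intermediate
9 | potassium enolate of 8 | CC(C)(C)[Si](C)(C)O[C@H]1CCC=C([O-])[C@@]1(C)CCCC(C)=C.[K+] | intermediate (not isolated)
10 | (5S,6S)-5-(tert-butyldimethylsilyloxy)-6-methyl-6-(4-methylpent-4-en-1-yl)cyclohex-1-en-1-yl trifluoromethanesulfonate | CC(C)(C)[Si](C)(C)O[C@H]1CCC=C(OS(=O)(=O)C(F)(F)F)[C@@]1(C)CCCC(C)=C | intermediate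
11 | (5S,6S)-5-hydroxy-6-methyl-6-(4-methylpent-4-en-1-yl)cyclohex-1-en-1-yl trifluoromethanesulfonate | O[C@H]1CCC=C(OS(=O)(=O)C(F)(F)F)[C@@]1(C)CCCC(C)=C | intermediate
12 | (R)-6-methyl-6-(4-methylpent-4-en-1-yl)-5-oxocyclohex-1-en-1-yl trifluoromethanesulfonate (ring B keto enol triflate: C5–OTf, C9=O, C10 quaternary) | O=C1CCC=C(OS(=O)(=O)C(F)(F)F)[C@@]1(C)CCCC(C)=C | intermediate
13 | bis(pinacolato)diboron | CC1(C)OB(OC1(C)C)B1OC(C)(C)C(C)(C)O1 | starting material
14 | C18 pinacol boronate of the ent-decal-5-en-9-one: 5,8a-dimethyl-5-[(4,4,5,5-tetramethyl-1,3,2-dioxaborolan-2-yl)methyl]-3,5,6,7,8,8a-hexahydronaphthalen-1(2H)-one, C19 methyl cis and CH2B trans to the C20 methyl | O=C1[C@]2(C)CCC[C@](C)(CB3OC(C)(C)C(C)(C)O3)C2=CCC1 | intermediate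
15 | 18-hydroxy ent-decal-5-en-9-one: 5-(hydroxymethyl)-5,8a-dimethyl-3,5,6,7,8,8a-hexahydronaphthalen-1(2H)-one, CH2OH trans to C20 | O=C1[C@]2(C)CCC[C@](C)(CO)C2=CCC1 | intermediate
16 | 18-hydroxy trans-decalin-9-one: 5-(hydroxymethyl)-5,8a-dimethyloctahydronaphthalen-1(2H)-one, H5 trans to C20 | O=C1[C@]2(C)CCC[C@](C)(CO)[C@H]2CCC1 | intermediate
17 | 18-benzyloxy trans-decalin-9-one (benzyl ether of 16) | O=C1[C@]2(C)CCC[C@](C)(COCc3ccccc3)[C@H]2CCC1 | intermediate
18 | potassium enolate of 17 (C8=C9) | [K+].[O-]C=1[C@]2(C)CCC[C@](C)(COCc3ccccc3)[C@H]2CCC=1 | intermediate (not isolated)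
19 | 18-benzyloxy C9 enol triflate (C8=C9) | FC(F)(F)S(=O)(=O)OC=1[C@]2(C)CCC[C@](C)(COCc3ccccc3)[C@H]2CCC=1 | intermediate
20 | (S)-citronellol | C[C@H](CCO)CCC=C(C)C | starting material
21 | (S)-citronellyl pivalate | C[C@H](CCOC(=O)C(C)(C)C)CCC=C(C)C | intermediate
22 | (S)-4-methyl-6-(pivaloyloxy)hexanoic acid | C[C@H](CCOC(=O)C(C)(C)C)CCC(=O)O | intermediate
23 | (R)-5-iodo-3-methylpentyl pivalate | C[C@H](CCOC(=O)C(C)(C)C)CCI | intermediate
24 | [(R)-3-methyl-5-(pivaloyloxy)pentyl]zinc iodide | C[C@H](CCOC(=O)C(C)(C)C)CC[Zn]I | intermediate (not isolated)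
25 | (13S)-18-benzyloxy-15-pivaloyloxy-17-nor-ent-labd-8-ene (C8=C9, H5 trans to C20) | C[C@H](CCOC(=O)C(C)(C)C)CCC=1[C@]2(C)CCC[C@](C)(COCc3ccccc3)[C@H]2CCC=1 | intermediate
26 | C8 alkylborane from 25 (BH2 on C8 and H on C9, both trans to C20) | C[C@H](CCOC(=O)C(C)(C)C)CC[C@H]1[C@]2(C)CCC[C@](C)(COCc3ccccc3)[C@H]2CC[C@@H]1B | intermediate (not isolated)
27 | (13S)-18-benzyloxy-15-pivaloyloxy-17-nor-ent-labdan-8-ol (8-OH and H9 trans to C20) | C[C@H](CCOC(=O)C(C)(C)C)CC[C@H]1[C@]2(C)CCC[C@](C)(COCc3ccccc3)[C@H]2CC[C@@H]1O | intermediate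
28 | (13S)-18-benzyloxy-15-pivaloyloxy-17-nor-ent-labdan-8-one (H9 trans to C20) | C[C@H](CCOC(=O)C(C)(C)C)CC[C@H]1[C@]2(C)CCC[C@](C)(COCc3ccccc3)[C@H]2CCC1=O | intermediate
29 | (13S)-18-benzyloxy-15-pivaloyloxy-ent-labd-8(17)-ene | C[C@H](CCOC(=O)C(C)(C)C)CC[C@H]1[C@]2(C)CCC[C@](C)(COCc3ccccc3)[C@H]2CCC1=C | intermediate
30 | 8,17-epoxide of 29 (epoxide oxygen trans, C17 cis to C20) | C[C@H](CCOC(=O)C(C)(C)C)CC[C@H]1[C@]2(C)CCC[C@](C)(COCc4ccccc4)[C@H]2CC[C@]13OC3 | intermediate
31 | (13S)-18-benzyloxy-ent-labdane-8,15-diol (8-OH trans, C17 cis to C20) | C[C@H](CCO)CC[C@H]1[C@]2(C)CCC[C@](C)(COCc3ccccc3)[C@H]2CC[C@]1(C)O | intermediate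
32 | benzyl malonate of 31 at O15 | C[C@H](CCOC(=O)CC(=O)OCc3ccccc3)CC[C@H]1[C@]2(C)CCC[C@](C)(COCc4ccccc4)[C@H]2CC[C@]1(C)O | intermediate
33 | CNP0324566.1: (13S)-ent-labdane-8,15,18-triol 15-(hydrogen malonate) | C[C@H](CCOC(=O)CC(=O)O)CC[C@H]1[C@]2(C)CCC[C@](C)(CO)[C@H]2CC[C@]1(C)O | target

**Step count and risks**

Total step count: 23. Longest linear sequence: 20 (steps 1–12 and 16–23); steps 13–15 form the three-step side-chain branch.

Steps most likely to fail:

Step 8. The insertion may run through the competing array, in which C4 attacks C5 from the side of the C1 tether and palladium sits on the C20 face. That reverses the facial selectivity at C4 and puts the boryl arm cis to C20. Lesser process risks are borylation at C5 before ring closure and 3-exo closure of C18–palladium onto C5=C6. The fallback uses known chemistry, sets out from borane 7 (made from 5 as in step 4) and returns at 15. It turns that facial preference to use: the C18 oxygen is brought in on the alkene and the palladium-bearing arm becomes the C19 methyl. Borane 7 is coupled (PdCl2(dppf), aq K3PO4, DMF) with 2-bromoallyl 4-methoxybenzyl ether to give (2S,3S)-3-(tert-butyldimethylsilyloxy)-2-{4-[(4-methoxybenzyloxy)methyl]pent-4-en-1-yl}-2-methylcyclohexan-1-one F1. KN(SiMe3)2 converts it into its potassium enolate F2, which PhNTf2 traps as the enol triflate F3. HF·pyridine frees the hydroxy enol triflate F4, and Dess–Martin oxidation gives the keto enol triflate F5. A reductive Heck cyclisation (Pd(OAc)2, PPh3, HCO2Na, Bu4NCl, DMF, 80 °C; 6-exo insertion, then hydride capture of the neopentyl palladium) should give the 18-(4-methoxybenzyloxy) ent-decal-5-en-9-one F6, with the new methyl cis and the CH2O arm trans to C20. DDQ in CH2Cl2/H2O then removes the 4-methoxybenzyl group to give 15.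

Step 4. The C5 ketone may be reduced by 9-BBN in competition with hydroboration of the allyl group, which would use up borane and erode the ketone. The fallback sets out from 5 and returns at 8. Iridium-catalysed hydroboration with pinacolborane ([Ir(cod)Cl]2, dppe, CH2Cl2, rt), which leaves ketones alone, gives the primary pinacol boronate F7. KHF2 in aqueous methanol converts it into the potassium trifluoroborate F8. Suzuki–Miyaura coupling of F8 with 6 (PdCl2(dppf), Cs2CO3, toluene/H2O, 80 °C) then gives 8.

Step 10. Hydrogen uptake at the trisubstituted C5=C6 bond, which lies between two quaternary carbons, may be slow, or the iridium catalyst may be tied up by the ketone and the alcohol. The fallback sets out from 15 and returns at 16. It is a hydrogen-atom-transfer hydrogenation (Mn(dpm)3 (cat.), PhSiH3, t-BuOOH, i-PrOH, rt), which proceeds through the tertiary C5 radical and should deliver the thermodynamically favoured trans ring fusion without a coordination step. It makes no new compound.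

Further compounds
F1 | step 8 | (2S,3S)-3-(tert-butyldimethylsilyloxy)-2-{4-[(4-methoxybenzyloxy)methyl]pent-4-en-1-yl}-2-methylcyclohexan-1-one | CC(C)(C)[Si](C)(C)O[C@H]1CCCC(=O)[C@@]1(C)CCCC(=C)COCc2ccc(OC)cc2
F2 | step 8 | potassium enolate of F1 | CC(C)(C)[Si](C)(C)O[C@H]1CCC=C([O-])[C@@]1(C)CCCC(=C)COCc2ccc(OC)cc2.[K+]
F3 | step 8 | (5S,6S)-5-(tert-butyldimethylsilyloxy)-6-{4-[(4-methoxybenzyloxy)methyl]pent-4-en-1-yl}-6-methylcyclohex-1-en-1-yl trifluoromethanesulfonate | CC(C)(C)[Si](C)(C)O[C@H]1CCC=C(OS(=O)(=O)C(F)(F)F)[C@@]1(C)CCCC(=C)COCc2ccc(OC)cc2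
F4 | step 8 | (5S,6S)-5-hydroxy-6-{4-[(4-methoxybenzyloxy)methyl]pent-4-en-1-yl}-6-methylcyclohex-1-en-1-yl trifluoromethanesulfonate | O[C@H]1CCC=C(OS(=O)(=O)C(F)(F)F)[C@@]1(C)CCCC(=C)COCc2ccc(OC)cc2
F5 | step 8 | (R)-6-{4-[(4-methoxybenzyloxy)methyl]pent-4-en-1-yl}-6-methyl-5-oxocyclohex-1-en-1-yl trifluoromethanesulfonate | O=C1CCC=C(OS(=O)(=O)C(F)(F)F)[C@@]1(C)CCCC(=C)COCc2ccc(OC)cc2
F6 | step 8 | 18-(4-methoxybenzyloxy) ent-decal-5-en-9-one (C19 methyl cis to C20) | O=C1[C@]2(C)CCC[C@](C)(COCc3ccc(OC)cc3)C2=CCC1
F7 | step 4 | (2S,3S)-3-(tert-butyldimethylsilyloxy)-2-methyl-2-[3-(4,4,5,5-tetramethyl-1,3,2-dioxaborolan-2-yl)propyl]cyclohexan-1-one | CC(C)(C)[Si](C)(C)O[C@H]1CCCC(=O)[C@@]1(C)CCCB2OC(C)(C)C(C)(C)O2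
F8 | step 4 | potassium {3-[(1S,2S)-2-(tert-butyldimethylsilyloxy)-1-methyl-6-oxocyclohexyl]propyl}trifluoroborate | CC(C)(C)[Si](C)(C)O[C@H]1CCCC(=O)[C@@]1(C)CCC[B-](F)(F)F.[K+]
F0 | step 10 | none | none
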